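**Retrosynthetic overview**
1. Target 21 ⇐ global O-debenzylation of lactone 20. The butyrolactone is the only ring made, closed in the penultimate step (step 11); all three arenes are bought.
2. 20 ⇐ lactonisation with α-epimerisation of hydroxy ester 19 ⇐ one double reductive removal of two Evans auxiliaries from 18.
3. Side chain: C–C bond between the carbinol carbon and the aryl-bearing carbon by Evans syn-aldol of an arylacetyl imide (15) with O-benzylvanillin; the arylacetyl unit comes from Pd α-arylation of aryl bromide 12.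
4. Key disconnection: the lactone Cα–Cβ bond of 12, joining two enolate α-carbons (both natively nucleophilic) by oxidative enolate heterocoupling of imide 5 and ester 9; one enolate is oxidised in the flask to an enolonium-type α-carbonyl species.
5. 5 ⇐ dihydroferulic acid 1 and auxiliary 3; 9 ⇐ 5-bromovanillin 6.

Assumption: simple reagents (BnBr, the Wittig ylide, TMSOTf, bases, catalysts) are not numbered. Compounds 12, 15, 17, 18 and 19 are carried as mixtures of epimers at the ester α-carbon (C2), so that centre is left undefined in their SMILES until step 11 fixes it.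

**Step 1**
Reactants: 1 dihydroferulic acid [3-(4-hydroxy-3-methoxyphenyl)propanoic acid]
Product: 2 3-[4-(benzyloxy)-3-methoxyphenyl]propanoic acid
Conditions: BnBr, NaOH, EtOH/H2O, reflux; then HCl
Reagents that add atoms: benzyl bromide, BrCc1ccccc1
Why: Williamson etherification; in aqueous NaOH the phenoxide is alkylated and any benzyl ester formed is saponified in situ, so the free acid is obtained directly.

**Step 2**
Reactants: 2 3-[4-(benzyloxy)-3-methoxyphenyl]propanoic acid; 3 (S)-4-benzyl-2-oxazolidinone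
Product: 5 (S)-4-benzyl-3-{3-[4-(benzyloxy)-3-methoxyphenyl]propanoyl}oxazolidin-2-one, via mixed pivalic anhydride 4 (not isolated)
Conditions: PivCl, Et3N, THF, −20 → 0 °C; then 3, LiCl, rt
Reagents that add atoms: none
Why: N-acylation of the oxazolidinone through the mixed pivalic anhydride (Et3N/LiCl protocol), attack occurring at the unhindered acyl group.

**Step 3**
Reactants: 6 5-bromovanillin (3-bromo-4-hydroxy-5-methoxybenzaldehyde)
Product: 7 4-(benzyloxy)-3-bromo-5-methoxybenzaldehyde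
Conditions: BnBr, K2CO3, DMF, 60 °C
Reagents that add atoms: benzyl bromide, BrCc1ccccc1
Why: Williamson etherification of the acidic, hindered phenol.

**Step 4**
Reactants: 7 4-(benzyloxy)-3-bromo-5-methoxybenzaldehyde
Product: 8 tert-butyl (E)-3-[4-(benzyloxy)-3-bromo-5-methoxyphenyl]prop-2-enoate
Conditions: Ph3P=CHCO2t-Bu, toluene, 90 °C
Reagents that add atoms: (tert-butoxycarbonylmethylene)triphenylphosphorane, CC(C)(C)OC(=O)C=P(c1ccccc1)(c1ccccc1)c1ccccc1
Why: Wittig olefination with a stabilised ylide, E-selective (the geometry is erased in step 5).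

**Step 5**
Reactants: 8 tert-butyl (E)-3-[4-(benzyloxy)-3-bromo-5-methoxyphenyl]prop-2-enoate
Product: 9 tert-butyl 3-[4-(benzyloxy)-3-bromo-5-methoxyphenyl]propanoate
Conditions: H2 (3 atm), RhCl(PPh3)3 (5 mol%), toluene/EtOH, 50 °C
Reagents that add atoms: none
Why: Homogeneous hydrogenation with RhCl(PPh3)3 reduces the conjugated alkene without hydrogenolysis of the aryl bromide or the benzyl ether.

**Step 6 (key step)**
Reactants: 5 (S)-4-benzyl-3-{3-[4-(benzyloxy)-3-methoxyphenyl]propanoyl}oxazolidin-2-one; 9 tert-butyl 3-[4-(benzyloxy)-3-bromo-5-methoxyphenyl]propanoate (1.5 equiv)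
Product: 12 tert-butyl (2RS,3R)-2-(4-benzyloxy-3-bromo-5-methoxybenzyl)-3-(4-benzyloxy-3-methoxybenzyl)-4-[(S)-4-benzyl-2-oxooxazolidin-3-yl]-4-oxobutanoate (C2 epimer mixture), via imide lithium Z-enolate 10 (not isolated), via ester lithium enolate 11 (not isolated)
Conditions: LiN(i-Pr)2 (2.6 equiv), THF, −78 °C; then Fe(acac)3 (2.6 equiv), −78 °C → rt
Reagents that add atoms: none
Why: Oxidative enolate heterocoupling: one-electron oxidation by Fe(acac)3 (trivalent iron) turns one enolate of the mixed aggregate into an electrophilic α-carbonyl radical (enolonium-type) that the other enolate captures, so two natively nucleophilic α-carbons are joined, imide–ester cross-coupling being favoured over homodimerisation; the bond forms on the face of the chelated Z-imide enolate opposite the auxiliary benzyl group (as in Evans alkylation), setting C3 as R, while C2 forms as a mixture (about 2:1 expected) that is corrected in step 11.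

**Step 7**
Reactants: 13 (S)-3-acetyl-4-benzyloxazolidin-2-one
Product: 14 (S)-4-benzyl-3-[1-(trimethylsilyloxy)ethenyl]oxazolidin-2-one
Conditions: TMSOTf, Et3N, CH2Cl2, 0 °C; pentane trituration, used crude
Reagents that add atoms: trimethylsilyl trifluoromethanesulfonate, C[Si](C)(C)OS(=O)(=O)C(F)(F)F
Why: Soft enolisation and O-silylation of the acetyl imide gives the silyl ketene N,O-acetal, a neutral enolate equivalent.

**Step 8**
Reactants: 12 heterocoupled bromide (C2 epimer mixture); 14 (S)-4-benzyl-3-[1-(trimethylsilyloxy)ethenyl]oxazolidin-2-one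
Product: 15 tert-butyl (2RS,3R)-2-{4-(benzyloxy)-3-[2-((S)-4-benzyl-2-oxooxazolidin-3-yl)-2-oxoethyl]-5-methoxybenzyl}-3-(4-benzyloxy-3-methoxybenzyl)-4-[(S)-4-benzyl-2-oxooxazolidin-3-yl]-4-oxobutanoate
Conditions: Pd(dba)2 (5 mol%), P(t-Bu)3 (10 mol%), ZnF2 (0.6 equiv), DMF, 80 °C
Reagents that add atoms: none
Why: Palladium-catalysed α-arylation of a silyl ketene N,O-acetal (ZnF2-promoted, Hartwig type): oxidative addition of the aryl bromide to zerovalent palladium, transmetallation of the fluoride-activated enolate and reductive elimination give the arylacetyl imide under near-neutral conditions that leave the succinate stereocentre untouched.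

**Step 9**
Reactants: 15 arylacetyl imide (C2 epimer mixture); 16 4-(benzyloxy)-3-methoxybenzaldehyde (O-benzylvanillin)
Product: 18 tert-butyl (2RS,3R)-2-{4-(benzyloxy)-3-[(1S,2S)-1-(4-(benzyloxy)-3-methoxyphenyl)-3-((S)-4-benzyl-2-oxooxazolidin-3-yl)-1-hydroxy-3-oxopropan-2-yl]-5-methoxybenzyl}-3-(4-benzyloxy-3-methoxybenzyl)-4-[(S)-4-benzyl-2-oxooxazolidin-3-yl]-4-oxobutanoate, via dibutylboron Z-enolate 17 (not isolated)
Conditions: Bu2BOTf, i-Pr2NEt, CH2Cl2, −78 → 0 °C; 16, −78 → 0 °C; pH 7 buffer, MeOH, H2O2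
Reagents that add atoms: none
Why: Evans syn-aldol: only the acidic arylacetyl imide is enolised (the branched succinyl imide and the ester are not), and the closed Zimmerman–Traxler transition state of the Z-boron enolate with the (S)-auxiliary gives the 2S,3S syn adduct, which becomes the 1S,2R side chain after reduction.

**Step 10**
Reactants: 18 syn-aldol bis-imide (C2 epimer mixture)
Product: 19 tert-butyl (2RS,3R)-2-{4-(benzyloxy)-3-[(1S,2R)-1-(4-(benzyloxy)-3-methoxyphenyl)-1,3-dihydroxypropan-2-yl]-5-methoxybenzyl}-3-(4-benzyloxy-3-methoxybenzyl)-4-hydroxybutanoate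
Conditions: LiBH4, MeOH, THF, 0 °C; NH4Cl (aq)
Reagents that add atoms: none
Why: Reductive cleavage of N-acyloxazolidinones with LiBH4 converts both exocyclic imide carbonyls into primary alcohols in one operation while the tert-butyl ester survives at 0 °C; no stereocentre is touched and auxiliary 3 is recovered.

**Step 11**
Reactants: 19 triol tert-butyl ester (C2 epimer mixture)
Product: 20 (3R,4R)-3-{4-(benzyloxy)-3-[(1S,2R)-1-(4-(benzyloxy)-3-methoxyphenyl)-1,3-dihydroxypropan-2-yl]-5-methoxybenzyl}-4-(4-benzyloxy-3-methoxybenzyl)dihydrofuran-2(3H)-one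
Conditions: KOt-Bu (0.3 equiv), THF, 0 °C → rt; AcOH
Reagents that add atoms: none
Why: Alkoxide-catalysed intramolecular transesterification (5-exo lactonisation) of the γ-hydroxy tert-butyl ester, with enolate equilibration of the lactone α-carbon to the thermodynamically preferred trans-3,4-dibenzyl lactone, which sets C3 as R from either C2 epimer.

**Step 12**
Reactants: 20 tribenzyl-protected lactone
Product: 21 (3R,4R)-3-{3-[(1S,2R)-1,3-dihydroxy-1-(4-hydroxy-3-methoxyphenyl)propan-2-yl]-4-hydroxy-5-methoxybenzyl}-4-(4-hydroxy-3-methoxybenzyl)dihydrofuran-2(3H)-one (target)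
Conditions: H2 (1 atm), 10% Pd/C, EtOAc/EtOH, rt, stopped at full debenzylation
Reagents that add atoms: none
Why: Hydrogenolysis of the three aryl benzyl ethers under neutral conditions; the secondary benzylic alcohol, the lactone and all four stereocentres are retained.

**Compound list**
1 | 3-(4-hydroxy-3-methoxyphenyl)propanoic acid (dihydroferulic acid) | COc1cc(CCC(=O)O)ccc1O | starting material
2 | 3-[4-(benzyloxy)-3-methoxyphenyl]propanoic acid | COc1cc(CCC(=O)O)ccc1OCc1ccccc1 | intermediate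
3 | (S)-4-benzyl-2-oxazolidinone | O=C1N[C@@H](Cc2ccccc2)CO1 | starting material
4 | 3-[4-(benzyloxy)-3-methoxyphenyl]propanoic pivalic anhydride | COc1cc(CCC(=O)OC(=O)C(C)(C)C)ccc1OCc1ccccc1 | intermediate (not isolated)
5 | (S)-4-benzyl-3-{3-[4-(benzyloxy)-3-methoxyphenyl]propanoyl}oxazolidin-2-one | COc1cc(CCC(=O)N2[C@@H](Cc3ccccc3)COC2=O)ccc1OCc1ccccc1 | intermediate
6 | 3-bromo-4-hydroxy-5-methoxybenzaldehyde (5-bromovanillin) | COc1cc(C=O)cc(Br)c1O | starting material
7 | 4-(benzyloxy)-3-bromo-5-methoxybenzaldehyde | COc1cc(C=O)cc(Br)c1OCc1ccccc1 | intermediate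
8 | tert-butyl (E)-3-[4-(benzyloxy)-3-bromo-5-methoxyphenyl]prop-2-enoate | COc1cc(/C=C/C(=O)OC(C)(C)C)cc(Br)c1OCc1ccccc1 | intermediate
9 | tert-butyl 3-[4-(benzyloxy)-3-bromo-5-methoxyphenyl]propanoate | COc1cc(CCC(=O)OC(C)(C)C)cc(Br)c1OCc1ccccc1 | intermediate
10 | lithium (Z)-enolate of imide 5 | [Li+].[O-]/C(=C\Cc1ccc(OCc2ccccc2)c(OC)c1)N1[C@@H](Cc2ccccc2)COC1=O | intermediate (not isolated)
11 | lithium enolate of ester 9 | [Li+].[O-]C(OC(C)(C)C)=CCc1cc(OC)c(OCc2ccccc2)c(Br)c1 | intermediate (not isolated)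
12 | tert-butyl (2RS,3R)-2-{[4-(benzyloxy)-3-bromo-5-methoxyphenyl]methyl}-3-{[4-(benzyloxy)-3-methoxyphenyl]methyl}-4-[(S)-4-benzyl-2-oxooxazolidin-3-yl]-4-oxobutanoate (C2 epimer mixture) | COc1cc(C[C@@H](C(=O)N2[C@@H](Cc3ccccc3)COC2=O)C(Cc2cc(OC)c(OCc3ccccc3)c(Br)c2)C(=O)OC(C)(C)C)ccc1OCc1ccccc1 | intermediate
13 | (S)-3-acetyl-4-benzyloxazolidin-2-one | CC(=O)N1[C@@H](Cc2ccccc2)COC1=O | starting material
14 | (S)-4-benzyl-3-[1-(trimethylsilyloxy)ethenyl]oxazolidin-2-one | C=C(O[Si](C)(C)C)N1[C@@H](Cc2ccccc2)COC1=O | intermediate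
15 | tert-butyl (2RS,3R)-2-{4-(benzyloxy)-3-[2-((S)-4-benzyl-2-oxooxazolidin-3-yl)-2-oxoethyl]-5-methoxybenzyl}-3-(4-benzyloxy-3-methoxybenzyl)-4-[(S)-4-benzyl-2-oxooxazolidin-3-yl]-4-oxobutanoate (C2 epimer mixture) | COc1cc(C[C@@H](C(=O)N2[C@@H](Cc3ccccc3)COC2=O)C(Cc2cc(OC)c(OCc3ccccc3)c(CC(=O)N3[C@@H](Cc4ccccc4)COC3=O)c2)C(=O)OC(C)(C)C)ccc1OCc1ccccc1 | intermediate
16 | 4-(benzyloxy)-3-methoxybenzaldehyde (O-benzylvanillin) | COc1cc(C=O)ccc1OCc1ccccc1 | starting material
17 | dibutylboron (Z)-enolate of the arylacetyl imide of 15 | COc1cc(C[C@@H](C(=O)N2[C@@H](Cc3ccccc3)COC2=O)C(Cc2cc(OC)c(OCc3ccccc3)c(/C=C(\OB(CCCC)CCCC)N3[C@@H](Cc4ccccc4)COC3=O)c2)C(=O)OC(C)(C)C)ccc1OCc1ccccc1 | intermediate (not isolated)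
18 | tert-butyl (2RS,3R)-2-{4-(benzyloxy)-3-[(1S,2S)-1-(4-(benzyloxy)-3-methoxyphenyl)-3-((S)-4-benzyl-2-oxooxazolidin-3-yl)-1-hydroxy-3-oxopropan-2-yl]-5-methoxybenzyl}-3-(4-benzyloxy-3-methoxybenzyl)-4-[(S)-4-benzyl-2-oxooxazolidin-3-yl]-4-oxobutanoate (C2 epimer mixture) | COc1cc(C[C@@H](C(=O)N2[C@@H](Cc3ccccc3)COC2=O)C(Cc2cc(OC)c(OCc3ccccc3)c([C@H](C(=O)N3[C@@H](Cc4ccccc4)COC3=O)[C@H](O)c3ccc(OCc4ccccc4)c(OC)c3)c2)C(=O)OC(C)(C)C)ccc1OCc1ccccc1 | intermediate
19 | tert-butyl (2RS,3R)-2-{4-(benzyloxy)-3-[(1S,2R)-1-(4-(benzyloxy)-3-methoxyphenyl)-1,3-dihydroxypropan-2-yl]-5-methoxybenzyl}-3-(4-benzyloxy-3-methoxybenzyl)-4-hydroxybutanoate (C2 epimer mixture) | COc1cc(C[C@@H](CO)C(Cc2cc(OC)c(OCc3ccccc3)c([C@H](CO)[C@H](O)c3ccc(OCc4ccccc4)c(OC)c3)c2)C(=O)OC(C)(C)C)ccc1OCc1ccccc1 | intermediate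
20 | (3R,4R)-3-{4-(benzyloxy)-3-[(1S,2R)-1-(4-(benzyloxy)-3-methoxyphenyl)-1,3-dihydroxypropan-2-yl]-5-methoxybenzyl}-4-(4-benzyloxy-3-methoxybenzyl)dihydrofuran-2(3H)-one | COc1cc(C[C@H]2COC(=O)[C@@H]2Cc2cc(OC)c(OCc3ccccc3)c([C@H](CO)[C@H](O)c3ccc(OCc4ccccc4)c(OC)c3)c2)ccc1OCc1ccccc1 | intermediate
21 | (3R,4R)-3-{3-[(1S,2R)-1,3-dihydroxy-1-(4-hydroxy-3-methoxyphenyl)propan-2-yl]-4-hydroxy-5-methoxybenzyl}-4-(4-hydroxy-3-methoxybenzyl)dihydrofuran-2(3H)-one | COc1cc(C[C@H]2COC(=O)[C@@H]2Cc2cc(OC)c(O)c([C@H](CO)[C@H](O)c3ccc(O)c(OC)c3)c2)ccc1O | target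

**Totals**
Total step count: 12. Longest linear sequence: 9 (steps 3, 4, 5, 6, 8, 9, 10, 11, 12; 6 → 7 → 8 → 9 → 12 → 15 → 18 → 19 → 20 → 21).

**Three steps most likely to fail, each with a fallback**

Step 6 (oxidative heterocoupling: homodimers, moderate yield, sensitivity to enolate aggregation). The fallback sets out from ester 9 (with imide 5) and comes back at 12. Ester 9 is α-hydroxylated (KN(SiMe3)2, 2-(phenylsulfonyl)-3-phenyloxaziridine, THF, −78 °C) to racemic tert-butyl 3-[4-(benzyloxy)-3-bromo-5-methoxyphenyl]-2-hydroxypropanoate F1. F1 is converted (Tf2O, 2,6-lutidine, CH2Cl2, −78 °C) into tert-butyl 3-[4-(benzyloxy)-3-bromo-5-methoxyphenyl]-2-(trifluoromethylsulfonyloxy)propanoate F2. The sodium enolate of imide 5 (NaN(SiMe3)2, THF, −78 °C) displaces the triflate by SN2 on the face opposite the auxiliary benzyl group and gives 12 with the same undefined C2. The ester α-carbon is then a preformed electrophile (a stoichiometric enolonium equivalent) instead of one generated by oxidation.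

Step 8 (α-arylation of a hindered, electron-rich aryl bromide in a substrate carrying an imide and an ester). The fallback sets out from 12 and comes back at 15. Stille coupling with allyltributylstannane (Pd(PPh3)4, DMF, 90 °C) gives the allyl arene F3. Oxidative cleavage (OsO4 cat., NaIO4, 2,6-lutidine, dioxane/H2O) gives the arylacetaldehyde F4. Pinnick oxidation (NaClO2, NaH2PO4, 2-methyl-2-butene, t-BuOH/H2O) gives the arylacetic acid F5. Mixed-anhydride acylation of auxiliary 3 (PivCl, Et3N, LiCl, THF) then gives 15.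

Step 10 (double LiBH4 reduction: endocyclic opening of the hindered succinyl imide, or over-reduction through a lactone formed in the flask). The fallback sets out from 18 and comes back at 19. LiOH/H2O2 (THF/H2O, 0 °C) hydrolyses both imides exocyclically to the diacid F6, with auxiliary 3 recovered. BH3·SMe2 (THF, 0 °C → rt) then reduces the two carboxylic acids selectively in the presence of the tert-butyl ester to give 19.

**Further compounds**
F1 | step 6 | tert-butyl 3-[4-(benzyloxy)-3-bromo-5-methoxyphenyl]-2-hydroxypropanoate (racemic) | COc1cc(CC(O)C(=O)OC(C)(C)C)cc(Br)c1OCc1ccccc1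
F2 | step 6 | tert-butyl 3-[4-(benzyloxy)-3-bromo-5-methoxyphenyl]-2-(trifluoromethylsulfonyloxy)propanoate (racemic) | COc1cc(CC(OS(=O)(=O)C(F)(F)F)C(=O)OC(C)(C)C)cc(Br)c1OCc1ccccc1
F3 | step 8 | tert-butyl (2RS,3R)-2-[3-allyl-4-(benzyloxy)-5-methoxybenzyl]-3-(4-benzyloxy-3-methoxybenzyl)-4-[(S)-4-benzyl-2-oxooxazolidin-3-yl]-4-oxobutanoate | COc1cc(C[C@@H](C(=O)N2[C@@H](Cc3ccccc3)COC2=O)C(Cc2cc(OC)c(OCc3ccccc3)c(CC=C)c2)C(=O)OC(C)(C)C)ccc1OCc1ccccc1
F4 | step 8 | tert-butyl (2RS,3R)-2-[4-(benzyloxy)-3-methoxy-5-(2-oxoethyl)benzyl]-3-(4-benzyloxy-3-methoxybenzyl)-4-[(S)-4-benzyl-2-oxooxazolidin-3-yl]-4-oxobutanoate | COc1cc(C[C@@H](C(=O)N2[C@@H](Cc3ccccc3)COC2=O)C(Cc2cc(OC)c(OCc3ccccc3)c(CC=O)c2)C(=O)OC(C)(C)C)ccc1OCc1ccccc1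
F5 | step 8 | {2-(benzyloxy)-5-[(2RS,3R)-3-(4-benzyloxy-3-methoxybenzyl)-4-((S)-4-benzyl-2-oxooxazolidin-3-yl)-2-(tert-butoxycarbonyl)-4-oxobutyl]-3-methoxyphenyl}acetic acid | COc1cc(C[C@@H](C(=O)N2[C@@H](Cc3ccccc3)COC2=O)C(Cc2cc(OC)c(OCc3ccccc3)c(CC(=O)O)c2)C(=O)OC(C)(C)C)ccc1OCc1ccccc1
F6 | step 10 | (2R,3RS)-2-(4-benzyloxy-3-methoxybenzyl)-3-{4-(benzyloxy)-3-[(1S,2S)-1-(4-(benzyloxy)-3-methoxyphenyl)-2-carboxy-1-hydroxyethyl]-5-methoxybenzyl}-4-(tert-butoxy)-4-oxobutanoic acid | COc1cc(C[C@@H](C(=O)O)C(Cc2cc(OC)c(OCc3ccccc3)c([C@H](C(=O)O)[C@H](O)c3ccc(OCc4ccccc4)c(OC)c3)c2)C(=O)OC(C)(C)C)ccc1OCc1ccccc1
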